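**Plan**

- Retrosynthesis: the acrylic acid C=C is cut back to an aryl aldehyde and malonic acid. Then the C1'–C2' bond (benzylic carbon to alkene) and the C3'–CH3 bond are cut together, giving a benzylic chloride, trimethylaluminium and a terminal alkyne. Last, the C3'–C4' bond is cut through an ynone to a Weinreb amide and a silylacetylene.
- Enabling feature (side chain numbered from the benzylic carbon C1' on the anisole ring): the C2'=C3' alkene is E-trisubstituted, with CH3 and the C4' carbinol on C3' and C1' on C2'. This is the imprint of a syn CH3–Al addition across a terminal alkyne C2'≡C3', followed by benzylation at C2' with retention.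
- Forward: no ring is formed. The C3'–C8' chain is built linearly (acid, Weinreb amide, silyl ynone, carbinol, silyl ether, terminal alkyne) and joined in one flask to methyl and to the acetal-masked benzylic chloride. Desilylation, acetylation, unmasking and a Doebner condensation finish the route.
- Stereochemistry: C4' (R) comes from catalytic asymmetric transfer hydrogenation of the ynone and is not touched again. The 2'E alkene comes from syn carbometalation plus stereoretentive coupling. The E acrylic acid comes from the decarboxylative Doebner condensation.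

Key step: step 7

Remark: in step 3 the alkynyl group is assumed to take the place that an aryl group holds in aryl ketone reductions with TsDPEN–ruthenium catalysts, so the (R,R)-ligand is expected to give the (R)-carbinol.

**Route**

Step 1
Reactants: 1 4-methylpent-3-enoic acid
Product: 3 N-methoxy-N,4-dimethylpent-3-enamide, via acyl imidazolide 2 (not isolated)
Conditions: CDI (1.1 equiv), CH2Cl2, 0 °C → rt; then MeNH(OMe)·HCl (1.2 equiv), rt
Reagents that add atoms: N,O-dimethylhydroxylamine hydrochloride, CNOC.Cl
Why: Carbonyldiimidazole activation gives the acyl imidazolide under neutral conditions (no acid chloride, so no ketene formation or migration of the β,γ-double bond), and aminolysis gives the Weinreb amide.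

Step 2
Reactants: 3 N-methoxy-N,4-dimethylpent-3-enamide; 4 ethynyltrimethylsilane
Product: 7 6-methyl-1-(trimethylsilyl)hept-5-en-1-yn-3-one, via lithium trimethylsilylacetylide 5 (not isolated), via lithium hemiaminal adduct 6 (not isolated)
Conditions: 4, n-BuLi, THF, −78 °C; then 3, −78 → −20 °C; cold 1 M HCl quench
Reagents that add atoms: none
Why: Weinreb ketone synthesis: the acetylide adds once to give the chelated tetrahedral adduct, which releases the ynone only on the cold acidic quench, so neither over-addition nor base-mediated conjugation of the skipped alkene is expected.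

Step 3
Reactants: 7 6-methyl-1-(trimethylsilyl)hept-5-en-1-yn-3-one
Product: 8 (R)-6-methyl-1-(trimethylsilyl)hept-5-en-1-yn-3-ol
Conditions: Ru[(R,R)-TsDPEN](p-cymene) (preformed 16-electron amido complex, 1 mol %; TsDPEN = N-tosyl-1,2-diphenylethylenediamine), i-PrOH (0.1 M), rt
Reagents that add atoms: none
Why: Noyori-type asymmetric transfer hydrogenation of an alkynyl ketone: hydride and proton pass from the Ru–H/N–H unit through a six-membered transition state in which the alkynyl group sits where an aryl group normally does, so the (R,R)-ligand should set the (R)-carbinol, with C=O reduced in preference to the alkyne and the trisubstituted alkene.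

Step 4
Reactants: 8 (R)-6-methyl-1-(trimethylsilyl)hept-5-en-1-yn-3-ol
Product: 9 (R)-tert-butyldimethyl{[6-methyl-1-(trimethylsilyl)hept-5-en-1-yn-3-yl]oxy}silane
Conditions: TBSCl, imidazole, DMF, rt
Reagents that add atoms: tert-butyldimethylsilyl chloride, CC(C)(C)[Si](C)(C)Cl
Why: Standard imidazole-promoted O-silylation of a secondary alcohol; the bulky, non-chelating silyl ether is chosen for the carbometalation and masks a volatile alcohol.

Step 5
Reactants: 9 (R)-tert-butyldimethyl{[6-methyl-1-(trimethylsilyl)hept-5-en-1-yn-3-yl]oxy}silane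
Product: 10 (R)-tert-butyldimethyl[(6-methylhept-5-en-1-yn-3-yl)oxy]silane
Conditions: K2CO3 (0.2 equiv), MeOH, rt
Reagents that add atoms: none
Why: Methoxide-mediated protodesilylation cleaves only the alkynyl C–Si bond; the hindered O–Si bond and the stereocentre are not affected.

Step 6
Reactants: 11 3-(chloromethyl)-4-methoxybenzaldehyde
Product: 12 2-[3-(chloromethyl)-4-methoxyphenyl]-1,3-dioxolane
Conditions: TMSOCH2CH2OTMS (1.2 equiv), TMSOTf (2 mol %), CH2Cl2, −78 → −20 °C; pyridine quench
Reagents that add atoms: 1,2-bis(trimethylsilyloxy)ethane, C[Si](C)(C)OCCO[Si](C)(C)C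
Why: Silyl-triflate-catalysed acetalisation with the bis-silyl ether (Noyori conditions) is driven by formation of hexamethyldisiloxane at low temperature, so the solvolysis-prone ortho-methoxybenzylic chloride is not exposed to free diol, protic acid or heat.

Step 7
Reactants: 10 (R)-tert-butyldimethyl[(6-methylhept-5-en-1-yn-3-yl)oxy]silane; 13 trimethylaluminium; 12 2-[3-(chloromethyl)-4-methoxyphenyl]-1,3-dioxolane
Product: 15 2-{3-[(2E,4R)-4-(tert-butyldimethylsilyloxy)-3,7-dimethylocta-2,6-dien-1-yl]-4-methoxyphenyl}-1,3-dioxolane, via alkenyldimethylalane 14 (not isolated)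
Conditions: 13 (2.5 equiv), Cp2ZrCl2 (0.25 equiv), CH2Cl2, 0 °C → rt; volatiles removed in vacuo, THF; 12, ZnCl2 (0.2 equiv), Pd(PPh3)4 (5 mol %), rt → 40 °C
Reagents that add atoms: none
Why: AlMe3 and Cp2ZrCl2 form a bimetallic methylzirconium–aluminium species that adds CH3 and metal across the terminal alkyne of 10 through a four-centre syn transition state, methyl going to the internal carbon (C3'–CH3 bond) and aluminium to the terminus, so that 14 carries Al cis to methyl. Oxidative addition of the benzylic C–Cl bond of 12 to zerovalent palladium, alkenyl transfer from aluminium (relayed by ZnCl2) and reductive elimination then form C1'–C2' with retention of alkene geometry, placing the arylmethyl group cis to methyl, which is the 2'E alkene. The closest known reaction type is the Negishi zirconium-catalysed carboalumination of terminal alkynes combined with palladium- or nickel-catalysed coupling of the alkenylalane with benzylic chlorides. No ring is closed and no stereocentre is created; the C4' centre lies outside the reacting bonds and cannot epimerise. The step needs regioselectivity (methyl internal) and syn stereospecificity, both supported by the terminal alkyne and the bulky, non-chelating silyl ether, while the trisubstituted C6'=C7' alkene does not carbometalate. Stripping excess AlMe3 and changing to THF before 12 is added keeps strong Lewis acid away from the aryl dioxolane.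

Step 8
Reactants: 15 2-{3-[(2E,4R)-4-(tert-butyldimethylsilyloxy)-3,7-dimethylocta-2,6-dien-1-yl]-4-methoxyphenyl}-1,3-dioxolane
Product: 16 (2E,4R)-1-[5-(1,3-dioxolan-2-yl)-2-methoxyphenyl]-3,7-dimethylocta-2,6-dien-4-ol
Conditions: TBAF (1.5 equiv), THF, rt; water work-up
Reagents that add atoms: none
Why: Fluoride-mediated silyl ether cleavage; the acetal, the skipped diene and the allylic stereocentre are inert to TBAF.

Step 9
Reactants: 16 (2E,4R)-1-[5-(1,3-dioxolan-2-yl)-2-methoxyphenyl]-3,7-dimethylocta-2,6-dien-4-ol
Product: 17 (2E,4R)-1-[5-(1,3-dioxolan-2-yl)-2-methoxyphenyl]-3,7-dimethylocta-2,6-dien-4-yl acetate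
Conditions: Ac2O, pyridine, DMAP (cat.), CH2Cl2, rt
Reagents that add atoms: acetic anhydride, CC(=O)OC(C)=O
Why: DMAP-catalysed O-acylation of the secondary allylic alcohol; the C4'–O bond is not broken, so configuration is retained.

Step 10
Reactants: 17 (2E,4R)-1-[5-(1,3-dioxolan-2-yl)-2-methoxyphenyl]-3,7-dimethylocta-2,6-dien-4-yl acetate
Product: 18 (2E,4R)-1-(5-formyl-2-methoxyphenyl)-3,7-dimethylocta-2,6-dien-4-yl acetate
Conditions: 1 M aq. HCl/THF (1:4), 0 °C → rt
Reagents that add atoms: water, O
Why: Acid-catalysed acetal hydrolysis, fast for the para-methoxy-stabilised oxocarbenium ion, so conditions mild enough to spare the allylic acetate and both trisubstituted alkenes should suffice.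

Step 11
Reactants: 18 (2E,4R)-1-(5-formyl-2-methoxyphenyl)-3,7-dimethylocta-2,6-dien-4-yl acetate
Product: 20 (2E)-3-{3-[(2E,4R)-4-acetoxy-3,7-dimethylocta-2,6-dien-1-yl]-4-methoxyphenyl}prop-2-enoic acid, via arylidenemalonic acid 19 (not isolated)
Conditions: malonic acid (2 equiv), pyridine, piperidine (0.1 equiv), 90 °C
Reagents that add atoms: malonic acid, OC(=O)CC(=O)O
Why: Doebner modification of the Knoevenagel condensation: condensation gives the arylidenemalonic acid, which loses CO2 in hot pyridine to give the E acrylic acid directly as the free acid, so no ester has to be cleaved beside the acetate.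

**Compound list**

1 | 4-methylpent-3-enoic acid | CC(C)=CCC(=O)O | starting material
2 | 1-(1H-imidazol-1-yl)-4-methylpent-3-en-1-one (acyl imidazolide) | CC(C)=CCC(=O)n1ccnc1 | intermediate
3 | N-methoxy-N,4-dimethylpent-3-enamide | CC(C)=CCC(=O)N(C)OC | intermediate
4 | ethynyltrimethylsilane | C#C[Si](C)(C)C | starting material
5 | lithium (trimethylsilyl)acetylide | [Li]C#C[Si](C)(C)C | intermediate
6 | lithium 3-[methoxy(methyl)amino]-6-methyl-1-(trimethylsilyl)hept-5-en-1-yn-3-olate | CC(C)=CCC(O[Li])(C#C[Si](C)(C)C)N(C)OC | intermediate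
7 | 6-methyl-1-(trimethylsilyl)hept-5-en-1-yn-3-one | CC(C)=CCC(=O)C#C[Si](C)(C)C | intermediate
8 | (R)-6-methyl-1-(trimethylsilyl)hept-5-en-1-yn-3-ol | C[Si](C)(C)C#C[C@@H](CC=C(C)C)O | intermediate
9 | (R)-tert-butyldimethyl{[6-methyl-1-(trimethylsilyl)hept-5-en-1-yn-3-yl]oxy}silane | C[Si](C)(C)C#C[C@@H](CC=C(C)C)O[Si](C)(C)C(C)(C)C | intermediate
10 | (R)-tert-butyldimethyl[(6-methylhept-5-en-1-yn-3-yl)oxy]silane | C#C[C@@H](CC=C(C)C)O[Si](C)(C)C(C)(C)C | intermediate
11 | 3-(chloromethyl)-4-methoxybenzaldehyde | COc1ccc(C=O)cc1CCl | starting material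
12 | 2-[3-(chloromethyl)-4-methoxyphenyl]-1,3-dioxolane | COc1ccc(C2OCCO2)cc1CCl | intermediate
13 | trimethylaluminium | C[Al](C)C | starting material
14 | [(1E,3R)-3-(tert-butyldimethylsilyloxy)-2,6-dimethylhepta-1,5-dien-1-yl]dimethylalane | C[Al](C)/C=C(\C)[C@@H](CC=C(C)C)O[Si](C)(C)C(C)(C)C | intermediate
15 | 2-{3-[(2E,4R)-4-(tert-butyldimethylsilyloxy)-3,7-dimethylocta-2,6-dien-1-yl]-4-methoxyphenyl}-1,3-dioxolane | COc1ccc(C2OCCO2)cc1C/C=C(\C)[C@@H](CC=C(C)C)O[Si](C)(C)C(C)(C)C | intermediate
16 | (2E,4R)-1-[5-(1,3-dioxolan-2-yl)-2-methoxyphenyl]-3,7-dimethylocta-2,6-dien-4-ol | COc1ccc(C2OCCO2)cc1C/C=C(\C)[C@@H](CC=C(C)C)O | intermediate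
17 | (2E,4R)-1-[5-(1,3-dioxolan-2-yl)-2-methoxyphenyl]-3,7-dimethylocta-2,6-dien-4-yl acetate | COc1ccc(C2OCCO2)cc1C/C=C(\C)[C@@H](CC=C(C)C)OC(C)=O | intermediate
18 | (2E,4R)-1-(5-formyl-2-methoxyphenyl)-3,7-dimethylocta-2,6-dien-4-yl acetate | COc1ccc(C=O)cc1C/C=C(\C)[C@@H](CC=C(C)C)OC(C)=O | intermediate
19 | 2-{3-[(2E,4R)-4-acetoxy-3,7-dimethylocta-2,6-dien-1-yl]-4-methoxybenzylidene}malonic acid | COc1ccc(C=C(C(=O)O)C(=O)O)cc1C/C=C(\C)[C@@H](CC=C(C)C)OC(C)=O | intermediate
20 | (2E)-3-{3-[(2E,4R)-4-acetoxy-3,7-dimethylocta-2,6-dien-1-yl]-4-methoxyphenyl}prop-2-enoic acid (CNP0206859.1) | COc1ccc(/C=C/C(=O)O)cc1C/C=C(\C)[C@@H](CC=C(C)C)OC(C)=O | target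

**Step count and risks**

Total steps: 11. Longest linear sequence: 10 steps (steps 1–5 and 7–11); step 6 is the one-step side branch.

Step 7. Three processes may go wrong:
- Residual methylalanes may ionise the electron-rich aryl dioxolane.
- Alkenyl transfer to the benzylpalladium intermediate may be slow, letting benzylic homocoupling compete.
- Some regiocontrol may be lost in the carbometalation, which a one-flask process cannot correct.

The fallback splits the step and reverses the polarity of the coupling; it sets out from 10 and 12 and comes back at 15. Alkyne 10 is carboaluminated as before, and the alane is quenched with iodine at −30 °C to give (R,E)-tert-butyl[(1-iodo-2,6-dimethylhepta-1,5-dien-3-yl)oxy]dimethylsilane F1, which is purified. Separately, 12 is treated with zinc dust and LiCl in THF to give [5-(1,3-dioxolan-2-yl)-2-methoxybenzyl]zinc chloride F2. Negishi coupling of F1 with F2 under Pd(PPh3)4 in THF should give 15 with retention of the alkene geometry. No alane is present while the acetal is in the flask.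

Step 3. Two processes may go wrong:
- The basic amido catalyst may move the C5=C6 double bond into conjugation before hydride transfer, since the C4 methylene lies between the carbonyl and the alkene.
- Enantiofacial discrimination may be incomplete.

The fallback takes the stereocentre from the chiral pool instead of creating it. It does not branch from a numbered compound: it replaces compounds 1 to 9, sets out from commercial methyl (R)-oxirane-2-carboxylate F3 and comes back at 10. Copper-catalysed opening of the epoxide at C3 with 2-methyl-1-propenylmagnesium bromide (CuBr·SMe2 cat., THF, −40 °C) should give methyl (R)-2-hydroxy-5-methylhex-4-enoate F4. Silylation (TBSCl, imidazole, DMF) gives methyl (R)-2-(tert-butyldimethylsilyloxy)-5-methylhex-4-enoate F5. Reduction with i-Bu2AlH in CH2Cl2 at −78 °C gives (R)-2-(tert-butyldimethylsilyloxy)-5-methylhex-4-enal F6. Ohira–Bestmann homologation (dimethyl (1-diazo-2-oxopropyl)phosphonate, K2CO3, MeOH, 0 °C) then gives alkyne 10.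

Step 11. Two processes may go wrong:
- The allylic acetate may undergo aminolysis or elimination in hot pyridine/piperidine.
- Decarboxylation of the arylidenemalonic acid may be incomplete.

The fallback changes the order so that no acetate is present during the condensation; it sets out from 16 and comes back at 20. Acetal hydrolysis of 16 (1 M aq. HCl/THF) gives 3-[(2E,4R)-4-hydroxy-3,7-dimethylocta-2,6-dien-1-yl]-4-methoxybenzaldehyde F7. Doebner condensation with malonic acid in pyridine/piperidine proceeds through the hydroxy arylidenemalonic acid F8 to (2E)-3-{3-[(2E,4R)-4-hydroxy-3,7-dimethylocta-2,6-dien-1-yl]-4-methoxyphenyl}prop-2-enoic acid F9. Treatment with Ac2O, pyridine and DMAP acetylates the alcohol and forms the mixed acetic anhydride F10 at the carboxyl group. Stirring with aqueous NaHCO3/THF at rt should hydrolyse the anhydride only and give 20.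

**Further compounds**

F1 | step 7 | (R,E)-tert-butyl[(1-iodo-2,6-dimethylhepta-1,5-dien-3-yl)oxy]dimethylsilane | I/C=C(\C)[C@@H](CC=C(C)C)O[Si](C)(C)C(C)(C)C
F2 | step 7 | [5-(1,3-dioxolan-2-yl)-2-methoxybenzyl]zinc chloride | COc1ccc(C2OCCO2)cc1C[Zn]Cl
F3 | step 3 | methyl (R)-oxirane-2-carboxylate (commercial) | COC(=O)[C@H]1CO1
F4 | step 3 | methyl (R)-2-hydroxy-5-methylhex-4-enoate | COC(=O)[C@H](O)CC=C(C)C
F5 | step 3 | methyl (R)-2-(tert-butyldimethylsilyloxy)-5-methylhex-4-enoate | COC(=O)[C@H](O[Si](C)(C)C(C)(C)C)CC=C(C)C
F6 | step 3 | (R)-2-(tert-butyldimethylsilyloxy)-5-methylhex-4-enal | O=C[C@H](O[Si](C)(C)C(C)(C)C)CC=C(C)C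
F7 | step 11 | 3-[(2E,4R)-4-hydroxy-3,7-dimethylocta-2,6-dien-1-yl]-4-methoxybenzaldehyde | COc1ccc(C=O)cc1C/C=C(\C)[C@@H](CC=C(C)C)O
F8 | step 11 | 2-{3-[(2E,4R)-4-hydroxy-3,7-dimethylocta-2,6-dien-1-yl]-4-methoxybenzylidene}malonic acid | COc1ccc(C=C(C(=O)O)C(=O)O)cc1C/C=C(\C)[C@@H](CC=C(C)C)O
F9 | step 11 | (2E)-3-{3-[(2E,4R)-4-hydroxy-3,7-dimethylocta-2,6-dien-1-yl]-4-methoxyphenyl}prop-2-enoic acid | COc1ccc(/C=C/C(=O)O)cc1C/C=C(\C)[C@@H](CC=C(C)C)O
F10 | step 11 | acetic (2E)-3-{3-[(2E,4R)-4-acetoxy-3,7-dimethylocta-2,6-dien-1-yl]-4-methoxyphenyl}prop-2-enoic anhydride | COc1ccc(/C=C/C(=O)OC(C)=O)cc1C/C=C(\C)[C@@H](CC=C(C)C)OC(C)=O
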